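J came slowly. In the green run after 5.00 min, L had lost 43.0% of its charge, yet J stood at 7.3%. Something stood between them, and that is Q.

common to all: L 0.20 M; G 0.92 mM; Z 0.40 mM
- green: E 0.20 M; X 0.36 mM; run made earlier
- grey: E 0.20 M; X 0.81 mM; run made earlier
- flask: E 0.200 M; X 0.54 mM

| run | time / min | J / % | L / % |
|---|---|---|---|
| green | 1.50 | 0.8 | 80.4 |
| green | 5.00 | 7.3 | 57.0 |
| green | 10.0 | 17.7 | 42.4 |
| green | 15.0 | 26.8 | 36.0 |
| green | 20.0 | 35.1 | 30.9 |
| green | 25.0 | 40.8 | 27.8 |
| green | 30.0 | 46.4 | 25.0 |
| grey | 2.50 | 1.8 | 75.4 |
| grey | 4.00 | 4.6 | 66.6 |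
| grey | 6.00 | 8.1 | 57.5 |
| grey | 10.0 | 16.8 | 45.9 |
| grey | 15.0 | 24.9 | 38.2 |
| grey | 20.0 | 33.1 | 33.4 |
| grey | 30.0 | 44.8 | 26.7 |

(standard deviation of a reading: 0.3 percentage points)

- what may be going on: G + X <-> D; E + Z + Q -> Z + J; L + G <-> G + Q
- "the catalyst" is G with its forms; Z is a second catalyst
- no earlier run changes the charge of E; that part of a forecast is a guess

- apparent order in E when 30% of the L are converted (percent change of the rate of making J for one percent more E charged)

The next run was to be the flask, with X between the two earlier charges. I had to decide whether E could stay as it was, with no run yet changing E.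

I wrote the balances in fractions of the charge: l + q + j = 1. L and E were charged equally, so neither is the limiting reagent, and e = 1 − j.

Late in each run, the rate of J over q·e read 0.0609 min⁻¹ in green and 0.0618 min⁻¹ in grey. I therefore took the rate as proportional to q and e, and assumed the proportion scales with the E charged.

I reckoned that one percent more E makes j about one percent larger at a given conversion. The E present then rises about one percent too, and the extra j comes out of q, which shrinks by j/q percent. At a fixed conversion, under that assumed rate law, the order in E is one minus j/q.

Interpolating to 30% conversion, green gave 0.115 and grey 0.129. Their middle, 0.122, is my drain ratio, the J standing over the Q standing at one conversion, as a reading from scattered runs. My order was 0.878.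

I left E at 0.200 M and charged X at 0.54 mM.

The forecast said 0.9, from 0.8 to 1, and cautioned: “The E dependence itself is assumed from the mechanism, since no run varied E.” My own order stood lower than its figure.

The flask gave 0.91, which read back through the rule is a drain ratio of 0.0900 against my 0.122.

    G + X ⇌ D (K = 1200 M⁻¹, k = 57.0 M⁻¹ s⁻¹)
    E + Z + Q → Z + J (k = 13.0 M⁻² s⁻¹)
    L + G ⇌ G + Q (K = 1.30, k = 3.50 M⁻¹ s⁻¹)

At 4.00 min, with 36.8% of the L converted, the flask held J 4.81% and Q 32.0%, a drain ratio of 0.150, and at 4.49 min Q was made 2.51 times as fast as it was used up, each step taken net. At 40.0 min Q was made at 0.498 of the rate it was used up, each step taken net, and the flask held J 54.1% and Q 24.5%, a drain ratio of 2.21.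

The runs are simulated for an exercise; scatter was added.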